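## Analysis of the target

Plakortolide Q is a cis-fused bicyclic peroxy lactone. A 1,2-dioxane (O1, O2, C3–C6) shares the C3–C4 bond with a γ-lactone (C1 carbonyl, C2, C3, C4 and the ring oxygen on C4). C6 carries a methyl group and the C7–C16 chain, which ends in a (13E,15E)-phenylbutadienyl unit. There are three stereocentres, C3 (R), C4 (R) and C6 (S); C4 and C6 are fully substituted. C2 on C3, the lactone oxygen on C4 and C7 on C6 lie on one face of the dioxane; H-3 and both methyl groups lie on the other. The sensitive groups are the O–O bond (reductants, phosphines, low-valent metals, hydrogenation catalysts), H-3 next to the peroxide (base-induced Kornblum–DeLaMare cleavage), the β-peroxy lactone (deprotonation at C2 expels O2 from C3) and the conjugated diene. The difficulty is to place two oxygen-bearing, fully substituted carbons 1,3 to each other across a peroxide with control of all three centres, and then to build a ten-carbon chain without losing the O–O bond. The strategy rests on one feature: C2 and C7 are cis across the peroxide and each is followed by exactly one more carbon (C1, C8). C2 and C7 can therefore be the two carbons of a ring double bond that bridges C3 and C6 in a 2,3-dioxabicyclo[2.2.2]octene, and C1 and C8 can be the two halves of one ethylene molecule.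

## Retrosynthetic reasoning

**Lactone C1–O bond.** The last bond made is the acyl–oxygen bond of the lactone, so 29 goes back to diol 27 (C1 a primary alcohol, C4–OH free) and from there to the bis-silyl ether 26. Closing the lactone last keeps the β-peroxy lactone out of every basic step. The forward reaction only has to oxidise C1 next to a tertiary alcohol, a peroxide and a diene; the cis fusion follows from C3 and C4.

**C13=C14.** 26 is cut into aldehyde 23 and phosphonate 24. The phosphonate brings C14–C16 with the C15=C16 E bond already in place, so only one new geometry has to be controlled. The diene is introduced after the saturation of step 14, which would not spare it.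

**C8–C9.** 23 comes from acetal 22, and 22 from alkene 21, which is cut at C8=C9 into aldehyde 17 and phosphonium salt 19 (from bromide 18). The cut is placed here because C8 is the carbon that the vinyl group on C6 can deliver as an aldehyde. The alkene geometry is irrelevant, and a metal-free hydrogen transfer saturates it without touching O–O.

**The two side arms.** 17, 16, 14 and 13 all derive from the two vinyl groups of 11. The vinyl groups differ at the allylic carbon: C3 bears a hydrogen, C6 is fully substituted. A hindered dialkylborane should take the C3 vinyl first (alcohol 13), silylation stores that oxygen (14), and a second hydroboration converts the C6 vinyl into the C8 alcohol 16. Hydroboration puts oxygen on the terminal carbons, so boron is never β to a peroxide oxygen.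

**Key disconnection, C1=C2 and C7=C8.** Both vinyl double bonds of 11 are cut and C2 is joined to C7: the retron of a ring-opening metathesis of 9 with 10. This converts a cis-3,6-disubstituted dioxane into a bicyclic endoperoxide, the one type of 1,2-dioxane that a carbocyclic diene gives in a single stereospecific step. The cis relation of the two arms becomes automatic, and 10 supplies exactly C1 and C8. The forward reaction must open only the strained alkene and leave O–O intact.

**C3–O2 and C6–O1.** 9 is the [4+2] adduct of diene 7 and 8 in its singlet state. The addition is suprafacial, so the only question is the face: the peroxide must form anti to the C4 silyloxy group, which places that oxygen on the side of the etheno bridge. The silyl ether is used because a free hydroxyl would steer the addition syn by hydrogen bonding.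

**The diene.** 7 comes from selenide 5 by selenoxide elimination, 5 from hydroxy selenide 4, and 4 from epoxide 3. A direct base-induced isomerisation of 3 was not chosen: two allylic ring methylenes and the methyl group all offer β-hydrogens, so its regiochemistry is not secured. It would also leave a free tertiary hydroxyl on a cyclohexadiene, which can dehydrate back to the aromatic ring of 1. Selenide opening at the secondary carbon, silylation, and elimination away from the hydrogen-free carbinol carbon leave no choice at any stage.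

**The stereocentre and the ring.** 3 is the mono-epoxide of 2, formed by enantioselective epoxidation of one of its two homotopic trisubstituted double bonds. 2 is the Birch reduction product of 1.

## Alternatives that were turned down

Alternative 1: The dioxane is disconnected at C4–C5 and O1–C6 into the α-hydroperoxy ketone A1 (C1–C4) and the enyne A2 (C5 to C13). In the forward step SnCl4 binds the ketone and the proximal peroxide oxygen of A1, the methylene of A2 attacks C4, and the tertiary propargylic cation at C6 is trapped by the peroxide oxygen to give the hydroxy ester A3. It is convergent, forms C4 and C6 in one step under the direction of C3, and delivers most of the chain and the C1 ester with the fragments; on step economy it is clearly stronger than the chosen route. Against it, A1 has an enolisable H-3 on the hydroperoxide carbon, so its configuration is labile and it is open to Kornblum–DeLaMare and Lewis-acid-induced cleavage. The C6 configuration depends on the capture of a nearly linear cation whose two substituents (methyl, alkynyl) differ little, and the C7≡C8 bond must later be saturated next to O–O. The chosen route is longer, but it sets the C3/C6 relation in a concerted suprafacial step and never handles a hydroperoxide.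

Alternative 2: The ring is disconnected at a C4=C5 double bond, back to the acyclic bis-vinyl peroxide A4. A chiral second-generation ruthenium alkylidene joins the isopropenyl group on C3 to one of the two diastereotopic vinyl groups on C6, with loss of ethylene, to give the dihydrodioxine A5. Its metathesis meets an unstrained dialkyl peroxide, which is better founded than metathesis on a bicyclic endoperoxide; on that point it is the safer key step. The later lactonisation onto C4=C5 would also set C4 by ring fusion, more reliably than the face selection of step 6. Against it, the two vinyl groups are remote from the only stereocentre, so C6 rests on reagent control in an untested setting. A4 needs a peroxide between a secondary allylic and a tertiary bis-allylic carbon. A5 still lacks the C4 oxygen, which means a halolactonisation and a reductive dehalogenation beside the peroxide. The chosen route has all three stereocentres in place before its metathesis, which creates none.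

Alternative 3: The O1–C6 bond is disconnected, with the C4 oxygen tied to C8 as an unsaturated δ-lactone in the hydroperoxide A6. An amine base adds the C3 hydroperoxide to C6, the β-carbon of the lactone, to give the bridged peroxy lactone A7. Peroxy-Michael closure is a known, mild way to 1,2-dioxanes; the bridge fixes the C4/C6 relation by geometry, and no transition metal comes near the peroxide. On stereocontrol at C6 it is stronger than the chosen route. Against it, the C3/C4 pair (a secondary hydroperoxide beside a fully substituted carbinol carbon) must be built first, and A6 again carries a base-labile H–C–OOH unit. C8 arrives as a carboxyl carbon, so the δ-lactone must be exchanged for the γ-lactone and C8 reduced beside O–O and a second carboxyl group. The chosen route delivers C1 and C8 at the alkene level, from which hydroboration reaches the needed alcohol level at both ends.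

Key step: step 7

Assumption: the facial sense of the epoxidation in step 2 is taken from the spiro transition-state model for 1-substituted cyclohexenes, which calls for the L-fructose-derived enantiomer of the Shi ketone; if the opposite sense were found, the D-fructose-derived ketone would be used and nothing else changes.
Remark: locants C1–C16, O1 and O2 are those of the target throughout; TBS = tert-butyldimethylsilyl, TBDPS = tert-butyldiphenylsilyl, TBSO and TBDPSO the corresponding silyloxy groups.

## Route

Step 1
Reactants: 1 m-xylene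
Product: 2 1,5-dimethylcyclohexa-1,4-diene
Conditions: Li, NH3 (l), t-BuOH, THF, −78 → −33 °C
Reagents that add atoms: none
Why: Birch reduction; the arene radical anion is protonated at the unsubstituted C2 and C5 of 1, so both methyl groups stay on double bonds and the non-conjugated 1,4-diene results; no stereocentre is formed.

Step 2
Reactants: 2 1,5-dimethylcyclohexa-1,4-diene
Product: 3 (1R,6S)-1,3-dimethyl-7-oxabicyclo[4.1.0]hept-3-ene
Conditions: L-fructose-derived Shi ketone (0.3 equiv), KHSO5 (as Oxone, 1 equiv), K2CO3, Bu4NHSO4, MeCN/CH2(OMe)2/aq. Na2B4O7 buffer, 0 °C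
Reagents that add atoms: potassium peroxymonosulfate, [K+].[O-]S(=O)(=O)OO
Why: Shi asymmetric epoxidation (chiral dioxirane, spiro transition state) of a trisubstituted alkene; the two double bonds of 2 are homotopic, so the face selection of the catalyst decides the enantiomer and sets the fully substituted C–O carbon (C4 of the target) as R; limiting the oxidant keeps the second double bond.

Step 3
Reactants: 3 (1R,6S)-1,3-dimethyl-7-oxabicyclo[4.1.0]hept-3-ene
Product: 4 (1R,6R)-1,3-dimethyl-6-(phenylselanyl)cyclohex-3-en-1-ol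
Conditions: (PhSe)2 (0.55 equiv), NaBH4, EtOH, 0 °C → reflux
Reagents that add atoms: diphenyl diselenide, c1ccccc1[Se][Se]c1ccccc1
Why: SN2 opening of the epoxide by benzeneselenolate at the less substituted carbon with inversion (trans-diaxial, Fürst–Plattner); the C–O bond at the fully substituted carbon is untouched, so its configuration is kept.

Step 4
Reactants: 4 (1R,6R)-1,3-dimethyl-6-(phenylselanyl)cyclohex-3-en-1-ol
Product: 5 (1R,6R)-1-(TBSO)-1,3-dimethyl-6-(phenylselanyl)cyclohex-3-ene
Conditions: t-BuMe2SiOTf, 2,6-lutidine, CH2Cl2, −78 → 0 °C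
Reagents that add atoms: tert-butyldimethylsilyl trifluoromethanesulfonate, CC(C)(C)[Si](C)(C)OS(=O)(=O)C(F)(F)F
Why: Silylation of a hindered tertiary alcohol with a silyl triflate and a non-nucleophilic base; it is done before the diene exists, so that no free tertiary allylic alcohol that could ionise and aromatise is ever handled.

Step 5
Reactants: 5 (1R,6R)-1-(TBSO)-1,3-dimethyl-6-(phenylselanyl)cyclohex-3-ene
Product: 7 (5R)-5-(TBSO)-1,5-dimethylcyclohexa-1,3-diene, via selenoxide 6 (not isolated)
Conditions: m-CPBA (1.05 equiv), CH2Cl2, −78 °C; then i-Pr2NH, −78 → 20 °C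
Reagents that add atoms: none
Why: Selenide oxidation and selenoxide syn-elimination; the only β-hydrogens are on the allylic CH2 (C5 of 5), the carbinol carbon having none, so the new double bond can only form in conjugation with the existing one; the amine traps the selenenic acid.

Step 6
Reactants: 7 (5R)-5-(TBSO)-1,5-dimethylcyclohexa-1,3-diene; 8 oxygen
Product: 9 (1R,4R,5R)-5-(TBSO)-1,5-dimethyl-2,3-dioxabicyclo[2.2.2]oct-7-ene (peroxide bridge anti to the silyloxy group)
Conditions: O2, tetraphenylporphyrin (cat.), visible light, CH2Cl2, −78 °C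
Reagents that add atoms: none
Why: Dye-sensitised photo-oxygenation, a suprafacial [4+2] cycloaddition of singlet oxygen to the s-cis ring diene, so C3–O2 and C6–O1 form on one face and C3 and C6 are set together. The face anti to the C4 silyloxy group is expected, because lone-pair repulsion with the allylic oxygen and the bulk of the pseudo-axial silyloxy group both disfavour the syn approach and no free OH is present to direct syn. A syn adduct, if formed, is a diastereomer and is removed by chromatography.

Step 7
Reactants: 9 (1R,4R,5R)-5-(TBSO)-1,5-dimethyl-2,3-dioxabicyclo[2.2.2]oct-7-ene; 10 ethylene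
Product: 11 (3R,4R,6R)-4-(TBSO)-3,6-diethenyl-4,6-dimethyl-1,2-dioxane
Conditions: second-generation Grubbs catalyst RuCl2(=CHPh)(H2IMes)(PCy3) (5 mol%), C2H4 (1 atm), CH2Cl2 (0.01 M), 20 °C; then ethyl vinyl ether
Reagents that add atoms: none
Why: Proposed new method: ring-opening metathesis of a 2,3-dioxabicyclo[2.2.2]octene with ethylene has not been shown; the closest known reactions are ring-opening metathesis with ethylene of 2-azabicyclo[2.2.2]octenes and 7-oxanorbornenes and cross-metathesis of alkenes that carry dialkyl peroxides. The ruthenium methylidene formed from the precatalyst and 10 adds [2+2] across the strained cis C2=C7 bond of 9, the ruthenacyclobutane cycloreverts so that the etheno bridge is cut, and the new alkylidene is capped by a second molecule of 10; this forms C1=C2 and C7=C8, with C1 and C8 both drawn from 10. No ring is closed (the carbocycle is opened and the 1,2-dioxane is what remains) and no stereocentre is created; C2 and C7 leave the step cis on C3 and C6 because they were the two ends of one bridge, and C4 keeps the configuration fixed in steps 2 and 6. The driving force is the relief of bicyclic strain together with the excess of 10; dilution and the ethylene atmosphere should hold back oligomerisation and the reverse ring closure, and the catalyst is destroyed with ethyl vinyl ether before the ethylene is released. The selectivity required is chemoselectivity, C=C against O–O: the divalent ruthenium centre must not insert into, or transfer an electron to, the peroxide, which would isomerise 9. In favour of the alkene are its strain and its cis-disubstituted nature, the attachment of O1 to the fully substituted C6, the absence of any O–H or carbonyl group that could assist O–O cleavage, and the mild temperature; against it, the C4 silyloxy group screens the alkene face next to the C4–C5 bridge, so the metal has to approach past the peroxide bridge.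

Step 8
Reactants: 11 (3R,4R,6R)-4-(TBSO)-3,6-diethenyl-4,6-dimethyl-1,2-dioxane
Product: 13 2-[(3R,4R,6R)-4-(TBSO)-6-ethenyl-4,6-dimethyl-1,2-dioxan-3-yl]ethan-1-ol, via alkylborane 12 (not isolated)
Conditions: (Me2CHCHMe)2BH (from BH3·SMe2 and 2-methylbut-2-ene, 1.2 equiv), THF, −10 → 0 °C; then NaBO3·4H2O, THF/H2O, 20 °C
Reagents that add atoms: sodium perborate, [Na+].[O-]OB=O
Why: Hydroboration–oxidation with a hindered dialkylborane; boron adds to the terminal carbon, so it is never β to a peroxide oxygen, and bis(3-methylbutan-2-yl)borane is much slower with a vinyl group on a fully substituted carbon, which should single out the C3 vinyl (C3 carries H) over the C6 vinyl. Perborate oxidises the C–B bond under conditions that spare the dialkyl peroxide and the silyl ether.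

Step 9
Reactants: 13 2-[(3R,4R,6R)-4-(TBSO)-6-ethenyl-4,6-dimethyl-1,2-dioxan-3-yl]ethan-1-ol
Product: 14 (3R,4R,6R)-4-(TBSO)-3-[2-(TBDPSO)ethyl]-6-ethenyl-4,6-dimethyl-1,2-dioxane
Conditions: t-BuPh2SiCl, imidazole, CH2Cl2, 20 °C
Reagents that add atoms: tert-butyl(chloro)diphenylsilane, CC(C)(C)[Si](Cl)(c1ccccc1)c1ccccc1
Why: Standard silylation of a primary alcohol; the TBDPS group is chosen because it survives the aqueous acid of step 15 and leaves together with the C4 silyl group in step 17.

Step 10
Reactants: 14 (3R,4R,6R)-4-(TBSO)-3-[2-(TBDPSO)ethyl]-6-ethenyl-4,6-dimethyl-1,2-dioxane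
Product: 16 (3R,4R,6S)-4-(TBSO)-3-[2-(TBDPSO)ethyl]-6-(2-hydroxyethyl)-4,6-dimethyl-1,2-dioxane, via B-alkyl-9-borabicyclononane 15 (not isolated)
Conditions: 9-BBN-H (3 equiv), THF, 20 → 45 °C; then NaBO3·4H2O, THF/H2O, 20 °C
Reagents that add atoms: sodium perborate, [Na+].[O-]OB=O
Why: Anti-Markovnikov hydroboration of the remaining, hindered vinyl group with an excess of the less demanding 9-BBN-H, then oxidation of the C–B bond; C8 becomes the primary alcohol.

Step 11
Reactants: 16 (3R,4R,6S)-4-(TBSO)-3-[2-(TBDPSO)ethyl]-6-(2-hydroxyethyl)-4,6-dimethyl-1,2-dioxane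
Product: 17 (3R,4R,6R)-4-(TBSO)-3-[2-(TBDPSO)ethyl]-4,6-dimethyl-6-(2-oxoethyl)-1,2-dioxane
Conditions: Dess–Martin periodinane, NaHCO3, CH2Cl2, 0 → 20 °C
Reagents that add atoms: none
Why: Dess–Martin oxidation, buffered and non-basic, stops at the aldehyde and does not touch the peroxide; the β-peroxy aldehyde is used at once.

Step 12
Reactants: 18 2-(4-bromobutyl)-1,3-dioxolane
Product: 19 [4-(1,3-dioxolan-2-yl)butyl]triphenylphosphonium bromide
Conditions: PPh3, MeCN, 80 °C
Reagents that add atoms: triphenylphosphine, c1ccc(cc1)P(c1ccccc1)c1ccccc1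
Why: SN2 quaternisation of triphenylphosphine by a primary bromide; the dioxolane is inert under neutral conditions.

Step 13
Reactants: 19 [4-(1,3-dioxolan-2-yl)butyl]triphenylphosphonium bromide; 17 (3R,4R,6R)-4-(TBSO)-3-[2-(TBDPSO)ethyl]-4,6-dimethyl-6-(2-oxoethyl)-1,2-dioxane
Product: 21 (3R,4R,6S)-4-(TBSO)-3-[2-(TBDPSO)ethyl]-6-[(2Z)-6-(1,3-dioxolan-2-yl)hex-2-en-1-yl]-4,6-dimethyl-1,2-dioxane, via ylide 20 (not isolated)
Conditions: 19, KN(SiMe3)2, THF, −78 → 0 °C; then 17, −78 → 0 °C
Reagents that add atoms: none
Why: Wittig olefination with a non-stabilised ylide at low temperature forms C8=C9, mainly Z; the geometry is of no consequence because this bond is saturated in step 14, and carbonyl addition should outrun α-deprotonation of the aldehyde.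

Step 14
Reactants: 21 (3R,4R,6S)-4-(TBSO)-3-[2-(TBDPSO)ethyl]-6-[(2Z)-6-(1,3-dioxolan-2-yl)hex-2-en-1-yl]-4,6-dimethyl-1,2-dioxane
Product: 22 (3R,4R,6S)-4-(TBSO)-3-[2-(TBDPSO)ethyl]-6-[6-(1,3-dioxolan-2-yl)hexyl]-4,6-dimethyl-1,2-dioxane
Conditions: KO2CN=NCO2K, AcOH, CH2Cl2/MeOH, 0 → 20 °C
Reagents that add atoms: none
Why: Diimide reduction, a concerted syn transfer of H2 to the isolated disubstituted C=C; diimide does not reduce O–O bonds, unlike catalytic hydrogenation.

Step 15
Reactants: 22 (3R,4R,6S)-4-(TBSO)-3-[2-(TBDPSO)ethyl]-6-[6-(1,3-dioxolan-2-yl)hexyl]-4,6-dimethyl-1,2-dioxane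
Product: 23 (3R,4R,6S)-4-(TBSO)-3-[2-(TBDPSO)ethyl]-4,6-dimethyl-6-(7-oxoheptyl)-1,2-dioxane
Conditions: TsOH·H2O (cat.), acetone/H2O, 40 °C
Reagents that add atoms: water, O
Why: Acid-catalysed acetal hydrolysis (transacetalisation with acetone); the dialkyl peroxide, the tertiary TBS ether and the primary TBDPS ether are stable to these mild conditions.

Step 16
Reactants: 24 diethyl [(2E)-3-phenylprop-2-en-1-yl]phosphonate; 23 (3R,4R,6S)-4-(TBSO)-3-[2-(TBDPSO)ethyl]-4,6-dimethyl-6-(7-oxoheptyl)-1,2-dioxane
Product: 26 (3R,4R,6S)-4-(TBSO)-3-[2-(TBDPSO)ethyl]-4,6-dimethyl-6-[(7E,9E)-10-phenyldeca-7,9-dien-1-yl]-1,2-dioxane, via phosphonate anion 25 (not isolated)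
Conditions: 24, NaN(SiMe3)2, THF, −78 °C; then 23, −78 → 20 °C
Reagents that add atoms: none
Why: Horner–Wadsworth–Emmons olefination with an allylic phosphonate anion; α-attack on the aldehyde and elimination give C13=C14 with E geometry (reversible addition, thermodynamic control), while C15=C16 is E from 24. No carbonyl group sits β to a peroxide oxygen at this stage, so the base has nothing to eliminate.

Step 17
Reactants: 26 (3R,4R,6S)-4-(TBSO)-3-[2-(TBDPSO)ethyl]-4,6-dimethyl-6-[(7E,9E)-10-phenyldeca-7,9-dien-1-yl]-1,2-dioxane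
Product: 27 (3R,4R,6S)-3-(2-hydroxyethyl)-4,6-dimethyl-6-[(7E,9E)-10-phenyldeca-7,9-dien-1-yl]-1,2-dioxan-4-ol
Conditions: HF·pyridine, pyridine, THF, 0 → 20 °C
Reagents that add atoms: none
Why: Fluoride-mediated cleavage of both silyl ethers under mildly acidic, buffered conditions, which avoid base at H-3 next to the peroxide; the diene is stable to buffered HF·pyridine.

Step 18
Reactants: 27 (3R,4R,6S)-3-(2-hydroxyethyl)-4,6-dimethyl-6-[(7E,9E)-10-phenyldeca-7,9-dien-1-yl]-1,2-dioxan-4-ol
Product: 29 plakortolide Q [(3S,4aR,7aR)-3,4a-dimethyl-3-[(7E,9E)-10-phenyldeca-7,9-dien-1-yl]tetrahydro-3H-furo[3,2-c][1,2]dioxin-6(4H)-one], via lactol 28 (not isolated)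
Conditions: TEMPO (0.2 equiv), PhI(OAc)2 (3 equiv), CH2Cl2, 20 °C
Reagents that add atoms: none
Why: Oxoammonium-mediated oxidative lactonisation of a 1,4-diol; the primary alcohol is oxidised to the aldehyde, the cis C4 hydroxyl closes the lactol, and this is oxidised to the γ-lactone. The tertiary alcohol, the peroxide and the diene are not affected, and the cis ring fusion is dictated by C3 and C4.

## Compound list

1 | m-xylene | Cc1cccc(C)c1 | starting material
2 | 1,5-dimethylcyclohexa-1,4-diene | CC1=CCC=C(C)C1 | intermediate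
3 | (1R,6S)-1,3-dimethyl-7-oxabicyclo[4.1.0]hept-3-ene | CC1=CC[C@@H]2O[C@]2(C)C1 | intermediate
4 | (1R,6R)-1,3-dimethyl-6-(phenylselanyl)cyclohex-3-en-1-ol | CC1=CC[C@@H]([Se]c2ccccc2)[C@](C)(O)C1 | intermediate
5 | (1R,6R)-1-(TBSO)-1,3-dimethyl-6-(phenylselanyl)cyclohex-3-ene | CC1=CC[C@@H]([Se]c2ccccc2)[C@](C)(O[Si](C)(C)C(C)(C)C)C1 | intermediate
6 | (1R,6R)-1-(TBSO)-1,3-dimethyl-6-(benzeneseleninyl)cyclohex-3-ene (both configurations at selenium) | CC1=CC[C@@H]([Se](=O)c2ccccc2)[C@](C)(O[Si](C)(C)C(C)(C)C)C1 | intermediate (not isolated)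
7 | (5R)-5-(TBSO)-1,5-dimethylcyclohexa-1,3-diene | C[C@]1(O[Si](C)(C)C(C)(C)C)C=CC=C(C)C1 | intermediate
8 | oxygen | O=O | starting material
9 | (1R,4R,5R)-5-(TBSO)-1,5-dimethyl-2,3-dioxabicyclo[2.2.2]oct-7-ene | C[C@@]1(C[C@@](C)(O[Si](C)(C)C(C)(C)C)[C@@H]2OO1)C=C2 | intermediate
10 | ethylene | C=C | starting material
11 | (3R,4R,6R)-4-(TBSO)-3,6-diethenyl-4,6-dimethyl-1,2-dioxane | C=C[C@@]1(C)C[C@@](C)(O[Si](C)(C)C(C)(C)C)[C@@H](C=C)OO1 | intermediate
12 | {2-[(3R,4R,6R)-4-(TBSO)-6-ethenyl-4,6-dimethyl-1,2-dioxan-3-yl]ethyl}bis(3-methylbutan-2-yl)borane | C=C[C@@]1(C)C[C@@](C)(O[Si](C)(C)C(C)(C)C)[C@@H](CCB(C(C)C(C)C)C(C)C(C)C)OO1 | intermediate (not isolated)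
13 | 2-[(3R,4R,6R)-4-(TBSO)-6-ethenyl-4,6-dimethyl-1,2-dioxan-3-yl]ethan-1-ol | C=C[C@@]1(C)C[C@@](C)(O[Si](C)(C)C(C)(C)C)[C@@H](CCO)OO1 | intermediate
14 | (3R,4R,6R)-4-(TBSO)-3-[2-(TBDPSO)ethyl]-6-ethenyl-4,6-dimethyl-1,2-dioxane | C=C[C@@]1(C)C[C@@](C)(O[Si](C)(C)C(C)(C)C)[C@@H](CCO[Si](c2ccccc2)(c2ccccc2)C(C)(C)C)OO1 | intermediate
15 | 9-{2-[(3R,4R,6S)-4-(TBSO)-3-[2-(TBDPSO)ethyl]-4,6-dimethyl-1,2-dioxan-6-yl]ethyl}-9-borabicyclo[3.3.1]nonane | C(C[C@@]1(C)C[C@@](C)(O[Si](C)(C)C(C)(C)C)[C@@H](CCO[Si](c2ccccc2)(c2ccccc2)C(C)(C)C)OO1)B1C2CCCC1CCC2 | intermediate (not isolated)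
16 | (3R,4R,6S)-4-(TBSO)-3-[2-(TBDPSO)ethyl]-6-(2-hydroxyethyl)-4,6-dimethyl-1,2-dioxane | OCC[C@@]1(C)C[C@@](C)(O[Si](C)(C)C(C)(C)C)[C@@H](CCO[Si](c2ccccc2)(c2ccccc2)C(C)(C)C)OO1 | intermediate
17 | (3R,4R,6R)-4-(TBSO)-3-[2-(TBDPSO)ethyl]-4,6-dimethyl-6-(2-oxoethyl)-1,2-dioxane | O=CC[C@@]1(C)C[C@@](C)(O[Si](C)(C)C(C)(C)C)[C@@H](CCO[Si](c2ccccc2)(c2ccccc2)C(C)(C)C)OO1 | intermediate
18 | 2-(4-bromobutyl)-1,3-dioxolane | BrCCCCC1OCCO1 | starting material
19 | [4-(1,3-dioxolan-2-yl)butyl]triphenylphosphonium bromide | [Br-].C1COC(CCCC[P+](c2ccccc2)(c2ccccc2)c2ccccc2)O1 | intermediate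
20 | [4-(1,3-dioxolan-2-yl)butylidene]triphenylphosphorane | C(CCCC1OCCO1)=P(c1ccccc1)(c1ccccc1)c1ccccc1 | intermediate (not isolated)
21 | (3R,4R,6S)-4-(TBSO)-3-[2-(TBDPSO)ethyl]-6-[(2Z)-6-(1,3-dioxolan-2-yl)hex-2-en-1-yl]-4,6-dimethyl-1,2-dioxane | C(/C=C\CCCC1OCCO1)[C@@]1(C)C[C@@](C)(O[Si](C)(C)C(C)(C)C)[C@@H](CCO[Si](c2ccccc2)(c2ccccc2)C(C)(C)C)OO1 | intermediate
22 | (3R,4R,6S)-4-(TBSO)-3-[2-(TBDPSO)ethyl]-6-[6-(1,3-dioxolan-2-yl)hexyl]-4,6-dimethyl-1,2-dioxane | C(CCCCCC1OCCO1)[C@@]1(C)C[C@@](C)(O[Si](C)(C)C(C)(C)C)[C@@H](CCO[Si](c2ccccc2)(c2ccccc2)C(C)(C)C)OO1 | intermediate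
23 | (3R,4R,6S)-4-(TBSO)-3-[2-(TBDPSO)ethyl]-4,6-dimethyl-6-(7-oxoheptyl)-1,2-dioxane | O=CCCCCCC[C@@]1(C)C[C@@](C)(O[Si](C)(C)C(C)(C)C)[C@@H](CCO[Si](c2ccccc2)(c2ccccc2)C(C)(C)C)OO1 | intermediate
24 | diethyl [(2E)-3-phenylprop-2-en-1-yl]phosphonate | CCOP(=O)(OCC)C/C=C/c1ccccc1 | starting material
25 | sodium salt of the α-carbanion of 24 | [Na+].CCOP(=O)(OCC)[CH-]/C=C/c1ccccc1 | intermediate (not isolated)
26 | (3R,4R,6S)-4-(TBSO)-3-[2-(TBDPSO)ethyl]-4,6-dimethyl-6-[(7E,9E)-10-phenyldeca-7,9-dien-1-yl]-1,2-dioxane | C(CCCCC/C=C/C=C/c1ccccc1)[C@@]1(C)C[C@@](C)(O[Si](C)(C)C(C)(C)C)[C@@H](CCO[Si](c2ccccc2)(c2ccccc2)C(C)(C)C)OO1 | intermediate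
27 | (3R,4R,6S)-3-(2-hydroxyethyl)-4,6-dimethyl-6-[(7E,9E)-10-phenyldeca-7,9-dien-1-yl]-1,2-dioxan-4-ol | C(CCCCC/C=C/C=C/c1ccccc1)[C@@]1(C)C[C@@](C)(O)[C@@H](CCO)OO1 | intermediate
28 | (3S,4aR,7aR)-3,4a-dimethyl-3-[(7E,9E)-10-phenyldeca-7,9-dien-1-yl]hexahydrofuro[3,2-c][1,2]dioxin-6-ol (both anomers) | C[C@]1(CCCCCC/C=C/C=C/c2ccccc2)C[C@@]2(C)OC(O)C[C@H]2OO1 | intermediate (not isolated)
29 | plakortolide Q | C[C@]1(CCCCCC/C=C/C=C/c2ccccc2)C[C@@]2(C)OC(=O)C[C@H]2OO1 | target

## Step count and least certain steps

Total step count: 18. Longest linear sequence: 17 steps (1–11 and 13–18; step 12 prepares the phosphonium salt on a side branch).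

**Step 7 (proposed new method).** The likely failure is that the catalyst attacks the peroxide instead of, or after, the alkene. Electron transfer from divalent ruthenium to the O–O bond would lead to rearrangement to a bis-epoxide or, through loss of H-3, to a hydroxy enone; liberated PCy3 could reduce the O–O bond; oligomerisation could set in if ethylene is depleted. The cause is that the alkene face next to the C4–C5 bridge is screened, so the metal approaches along the peroxide bridge, and bicyclic endoperoxides isomerise far more easily than the monocyclic dialkyl peroxides for which metathesis is established. The fallback uses known chemistry, sets out from 9 and cuts the same C2=C7 bond by oxidation. Dihydroxylation with OsO4 (cat.) and N-methylmorpholine N-oxide in acetone/water, a reaction established for 2,3-dioxabicyclo[2.2.2]octenes, should give the cis-diol F1; the configuration of its two new carbinol carbons is immaterial. NaIO4 in THF/water cleaves it to the dialdehyde F2, which is not stored but treated at −78 °C with methylenetriphenylphosphorane (from Ph3PCH3Br and KN(SiMe3)2) to give 11, where the route is rejoined. C1 and C8 then come from the ylide instead of from 10.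

**Step 8.** The likely failure is insufficient discrimination between the two vinyl groups, giving the regioisomeric alcohol or the diol. Both are terminal, and the C3 vinyl is itself flanked by the silyloxy-bearing C4. The fallback sets out from 11 and uses cross-metathesis with vinylboronic acid pinacol ester (second-generation Hoveyda–Grubbs catalyst, RuCl2(=CH-C6H4-2-O-i-Pr)(H2IMes), CH2Cl2, 40 °C). A vinyl group on a fully substituted allylic carbon, such as the one on C6, is essentially inert in cross-metathesis, so only the C3 vinyl should be exchanged, giving the (E)-alkenyl boronate F3. NaBO3·4H2O oxidises its C–B bond to the enol and hence to the aldehyde F4, and NaBH4 in methanol reduces this to 13.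

**Step 13.** The likely failure is α-deprotonation of 17 by the ylide followed by β-elimination of O1 from C6, which opens the dioxane. 17 is a β-peroxy aldehyde whose fully substituted β-carbon slows carbonyl addition. The fallback reverses the polarity, so that no aldehyde sits β to the peroxide, and sets out from 16. Mitsunobu thioetherification with 1-phenyl-1H-tetrazole-5-thiol (PPh3, diisopropyl azodicarboxylate) gives the tetrazolyl sulfide F5, and H2O2 with (NH4)6Mo7O24 oxidises it to the sulfone F6. Julia–Kocienski olefination (KN(SiMe3)2, THF, −78 °C) with 4-(1,3-dioxolan-2-yl)butanal F7, made from 18 by Kornblum oxidation (DMSO, NaHCO3), gives the (E)-alkene F8. Diimide reduction as in step 14 then gives 22.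

**Step 16.** The likely failure is incomplete E selectivity at C13=C14, or attack through the γ-carbon of the allylic anion. The fallback sets out from 23: a Wittig reaction with the ylide of cinnamyltriphenylphosphonium chloride (KN(SiMe3)2, THF, −78 → 20 °C) gives 26 together with its (13Z,15E)-isomer F9. The mixture is equilibrated to 26 with a catalytic amount of iodine in daylight.

## Further compounds

F1 | step 7 | (1R,4R,5R,6S,8R)-8-(TBSO)-1,8-dimethyl-2,3-dioxabicyclo[2.2.2]octane-5,6-diol (cis-diol, drawn on the face away from the silyloxy group) | C[C@@]1(C[C@@](C)(O[Si](C)(C)C(C)(C)C)[C@@H]2OO1)[C@@H](O)[C@H]2O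
F2 | step 7 | (3S,4R,6R)-4-(TBSO)-4,6-dimethyl-1,2-dioxane-3,6-dicarbaldehyde | O=C[C@@]1(C)C[C@@](C)(O[Si](C)(C)C(C)(C)C)[C@@H](C=O)OO1
F3 | step 8 | (3R,4R,6R)-4-(TBSO)-6-ethenyl-4,6-dimethyl-3-[(E)-2-(4,4,5,5-tetramethyl-1,3,2-dioxaborolan-2-yl)ethenyl]-1,2-dioxane | C=C[C@@]1(C)C[C@@](C)(O[Si](C)(C)C(C)(C)C)[C@@H](/C=C/B2OC(C)(C)C(C)(C)O2)OO1
F4 | step 8 | [(3R,4R,6R)-4-(TBSO)-6-ethenyl-4,6-dimethyl-1,2-dioxan-3-yl]acetaldehyde | C=C[C@@]1(C)C[C@@](C)(O[Si](C)(C)C(C)(C)C)[C@@H](CC=O)OO1
F5 | step 13 | 5-({2-[(3R,4R,6R)-4-(TBSO)-3-[2-(TBDPSO)ethyl]-4,6-dimethyl-1,2-dioxan-6-yl]ethyl}sulfanyl)-1-phenyl-1H-tetrazole | C(CSc1nnnn1-c1ccccc1)[C@@]1(C)C[C@@](C)(O[Si](C)(C)C(C)(C)C)[C@@H](CCO[Si](c2ccccc2)(c2ccccc2)C(C)(C)C)OO1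
F6 | step 13 | 5-({2-[(3R,4R,6R)-4-(TBSO)-3-[2-(TBDPSO)ethyl]-4,6-dimethyl-1,2-dioxan-6-yl]ethyl}sulfonyl)-1-phenyl-1H-tetrazole | C(CS(=O)(=O)c1nnnn1-c1ccccc1)[C@@]1(C)C[C@@](C)(O[Si](C)(C)C(C)(C)C)[C@@H](CCO[Si](c2ccccc2)(c2ccccc2)C(C)(C)C)OO1
F7 | step 13 | 4-(1,3-dioxolan-2-yl)butanal | O=CCCCC1OCCO1
F8 | step 13 | (3R,4R,6S)-4-(TBSO)-3-[2-(TBDPSO)ethyl]-6-[(2E)-6-(1,3-dioxolan-2-yl)hex-2-en-1-yl]-4,6-dimethyl-1,2-dioxane | C(/C=C/CCCC1OCCO1)[C@@]1(C)C[C@@](C)(O[Si](C)(C)C(C)(C)C)[C@@H](CCO[Si](c2ccccc2)(c2ccccc2)C(C)(C)C)OO1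
F9 | step 16 | (3R,4R,6S)-4-(TBSO)-3-[2-(TBDPSO)ethyl]-4,6-dimethyl-6-[(7Z,9E)-10-phenyldeca-7,9-dien-1-yl]-1,2-dioxane | C(CCCCC/C=C\C=C\c1ccccc1)[C@@]1(C)C[C@@](C)(O[Si](C)(C)C(C)(C)C)[C@@H](CCO[Si](c2ccccc2)(c2ccccc2)C(C)(C)C)OO1
A1 | alternative 1 | methyl (3R)-3-hydroperoxy-4-oxopentanoate | COC(=O)C[C@@H](OO)C(C)=O
A2 | alternative 1 | tert-butyl[(8-methylnon-8-en-6-yn-1-yl)oxy]diphenylsilane | C=C(C)C#CCCCCCO[Si](c1ccccc1)(c1ccccc1)C(C)(C)C
A3 | alternative 1 | methyl 2-[(3R,4R,6R)-6-{7-[(tert-butyldiphenylsilyl)oxy]hept-1-yn-1-yl}-4-hydroxy-4,6-dimethyl-1,2-dioxan-3-yl]acetate | CC(C)(C)[Si](OCCCCCC#C[C@@]1(C)C[C@@](C)(O)[C@@H](CC(=O)OC)OO1)(c1ccccc1)c1ccccc1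
A4 | alternative 2 | tert-butyl (3R)-4-methyl-3-[(3-methylpenta-1,4-dien-3-yl)peroxy]pent-4-enoate | C=CC(C)(C=C)OO[C@H](CC(=O)OC(C)(C)C)C(C)=C
A5 | alternative 2 | tert-butyl 2-[(3R,6S)-6-ethenyl-4,6-dimethyl-3,6-dihydro-1,2-dioxin-3-yl]acetate | C=C[C@@]1(C)C=C(C)[C@@H](CC(=O)OC(C)(C)C)OO1
A6 | alternative 3 | tert-butyl (3R)-3-[(2R)-2,4-dimethyl-6-oxo-3,6-dihydro-2H-pyran-2-yl]-3-hydroperoxypropanoate | CC(C)(C)OC(=O)C[C@@H](OO)[C@@]1(C)CC(C)=CC(=O)O1
A7 | alternative 3 | tert-butyl 2-[(1R,4R,5R)-1,5-dimethyl-7-oxo-2,3,6-trioxabicyclo[3.3.1]nonan-4-yl]acetate | CC(C)(C)OC(=O)C[C@H]1OO[C@]2(C)C[C@@]1(C)OC(=O)C2
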